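**Retrosynthetic overview**

1. The target 29 comes from the fully silylated (2S)-flavanone 28 by one global desilylation.
2. Ring C is opened at C4–C4a: 28 comes from the (3S)-3-aryl-3-aryloxypropanoic acid 26 by intramolecular Friedel–Crafts acylation. The strategy rests on ring A: C8 carries the 3-hydroxy-3-methylbutyl chain, so C4a is the only free carbon ortho to O1, and an acyl carbon tethered through O1–C2–C3 can close only there.
3. The O1–C2 bond and the C2 stereocentre of 26 come from an iridium-catalysed asymmetric allylic etherification of ring A phenol 9 with ring B cinnamyl carbonate 20, followed by hydroboration and oxidation of the vinyl group to the acid.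
4. Phenol 9 comes from phloroglucinol through a dihydrocoumarin, whose lactone marks the future O1, and MeMgBr. Carbonate 20, with the chromene already in place, comes from 4-bromoresorcinol through a chromanone, the chromene and a Heck reaction.
5. Order of ring formation: ring A is bought, the pyran ring on ring B is made early, and ring C is closed last.

Key step: step 14

Assumption: the phosphoramidite in step 11 is taken to induce in the same sense as with simple cinnamyl carbonates, the (Sa,Sc,Sc) ligand giving the (S)-aryl ether; if a model run shows the opposite sense, the antipodal ligand is used.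

**Step 1**
Reactants: 1 phloroglucinol; 2 acrylic acid
Product: 4 5,7-dihydroxychroman-2-one, via arylpropanoic acid 3 (not isolated)
Conditions: Amberlyst-15, toluene, reflux (Dean–Stark), 1 in excess
Reagents that add atoms: none
Why: Acid-catalysed Friedel–Crafts conjugate addition of the phloroglucinol ring to acrylic acid gives acid 3, which lactonises onto an ortho hydroxyl as water is removed; because 1 is symmetric only one dihydrocoumarin can form, and the excess of 1 suppresses double alkylation.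

**Step 2**
Reactants: 4 5,7-dihydroxychroman-2-one
Product: 5 5,7-bis(triisopropylsilyloxy)chroman-2-one
Conditions: TIPSOTf, 2,6-lutidine, CH2Cl2, 0 °C
Reagents that add atoms: triisopropylsilyl trifluoromethanesulfonate, CC(C)[Si](OS(=O)(=O)C(F)(F)F)(C(C)C)C(C)C
Why: Silyl ether formation with a silyl triflate and a non-nucleophilic base protects both phenols without opening the aryl lactone, which keeps the third oxygen (the future O1) distinct from the two that become the C5 and C7 hydroxyls.

**Step 3**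
Reactants: 5 5,7-bis(triisopropylsilyloxy)chroman-2-one
Product: 7 2-(3-hydroxy-3-methylbutyl)-3,5-bis(triisopropylsilyloxy)phenol, via methyl ketone 6 (not isolated)
Conditions: MeMgBr (3.5 equiv), THF, 0 °C to rt; aq NH4Cl
Reagents that add atoms: methylmagnesium bromide, C[Mg]Br
Why: Double Grignard addition to the aryl ester: the first equivalent opens the lactone to ketone 6 with release of the magnesium phenoxide, the second adds to the ketone to give the tertiary alcohol, and the aryl triisopropylsilyl ethers are inert to the reagent.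

**Step 4**
Reactants: 7 2-(3-hydroxy-3-methylbutyl)-3,5-bis(triisopropylsilyloxy)phenol
Product: 9 2-[3-methyl-3-(triethylsilyloxy)butyl]-3,5-bis(triisopropylsilyloxy)phenol, via bis(triethylsilyl) ether 8 (not isolated)
Conditions: TESOTf, 2,6-lutidine, CH2Cl2, −78 to 0 °C; then K2CO3, MeOH–THF, 0 °C
Reagents that add atoms: triethylsilyl trifluoromethanesulfonate, CC[Si](CC)(CC)OS(=O)(=O)C(F)(F)F
Why: The silyl triflate silylates both the phenol and the tertiary alcohol, and selective base-mediated methanolysis then removes only the aryl triethylsilyl ether, since aryl silyl ethers are much more labile to methoxide than alkyl ones and the bulkier triisopropylsilyl groups react far more slowly.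

**Step 5**
Reactants: 10 4-bromoresorcinol; 11 3-methylbut-2-enoic acid
Product: 13 6-bromo-7-hydroxy-2,2-dimethylchroman-4-one, via aryl enone 12 (not isolated)
Conditions: P2O5–MeSO3H (1:10), 70 °C
Reagents that add atoms: none
Why: Friedel–Crafts acylation at C6 of the resorcinol (bromine blocks C4 and C2 is hindered) followed by intramolecular oxa-Michael addition of the ortho hydroxyl to enone 12 gives the 2,2-dimethylchroman-4-one, with bromine placed so that the later chromene is linearly fused.

**Step 6**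
Reactants: 13 6-bromo-7-hydroxy-2,2-dimethylchroman-4-one
Product: 14 6-bromo-2,2-dimethyl-7-(triisopropylsilyloxy)chroman-4-one
Conditions: TIPSCl, imidazole, DMF, rt to 40 °C
Reagents that add atoms: triisopropylsilyl chloride, CC(C)[Si](Cl)(C(C)C)C(C)C
Why: Standard imidazole-promoted silyl ether formation masks the acidic phenol, which would otherwise retard ketone reduction as its phenoxide.

**Step 7**
Reactants: 14 6-bromo-2,2-dimethyl-7-(triisopropylsilyloxy)chroman-4-one
Product: 16 6-bromo-2,2-dimethyl-7-(triisopropylsilyloxy)-2H-chromene, via chromanol 15 (not isolated)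
Conditions: NaBH4, MeOH–THF, 0 °C; then p-TsOH·H2O (cat.), toluene, 80 °C
Reagents that add atoms: none
Why: Borohydride reduction of the aryl ketone and acid-catalysed E1 dehydration of the benzylic alcohol, whose cation is stabilised by the ring oxygen and the para silyloxy group, is the standard chromanone-to-2H-chromene conversion.

**Step 8**
Reactants: 16 6-bromo-2,2-dimethyl-7-(triisopropylsilyloxy)-2H-chromene; 17 methyl acrylate
Product: 18 methyl (E)-3-[2,2-dimethyl-7-(triisopropylsilyloxy)-2H-chromen-6-yl]prop-2-enoate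
Conditions: Pd2(dba)3 (cat.), [HP(t-Bu)3]BF4 (cat.), Cy2NMe, 1,4-dioxane, 80 °C
Reagents that add atoms: none
Why: Mizoroki–Heck reaction: oxidative addition of the hindered electron-rich aryl bromide to zerovalent palladium bearing the bulky phosphine, acrylate insertion and syn β-hydride elimination give the E-cinnamate, the hindered chromene alkene being a much poorer acceptor than methyl acrylate.

**Step 9**
Reactants: 18 methyl (E)-3-[2,2-dimethyl-7-(triisopropylsilyloxy)-2H-chromen-6-yl]prop-2-enoate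
Product: 19 (E)-3-[2,2-dimethyl-7-(triisopropylsilyloxy)-2H-chromen-6-yl]prop-2-en-1-ol
Conditions: i-Bu2AlH, CH2Cl2, −78 °C; aq potassium sodium tartrate
Reagents that add atoms: none
Why: 1,2-Reduction of the unsaturated ester by the aluminium hydride at low temperature gives the E-allylic alcohol without touching the silyl ether or the chromene alkene.

**Step 10**
Reactants: 19 (E)-3-[2,2-dimethyl-7-(triisopropylsilyloxy)-2H-chromen-6-yl]prop-2-en-1-ol
Product: 20 (E)-3-[2,2-dimethyl-7-(triisopropylsilyloxy)-2H-chromen-6-yl]prop-2-en-1-yl methyl carbonate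
Conditions: ClCO2Me, pyridine, CH2Cl2, 0 °C
Reagents that add atoms: methyl chloroformate, COC(=O)Cl
Why: Acylation of the primary alcohol with the chloroformate installs the carbonate leaving group for allylic substitution.

**Step 11**
Reactants: 9 2-[3-methyl-3-(triethylsilyloxy)butyl]-3,5-bis(triisopropylsilyloxy)phenol; 20 (E)-3-[2,2-dimethyl-7-(triisopropylsilyloxy)-2H-chromen-6-yl]prop-2-en-1-yl methyl carbonate
Product: 22 6-[(1S)-1-{2-[3-methyl-3-(triethylsilyloxy)butyl]-3,5-bis(triisopropylsilyloxy)phenoxy}prop-2-en-1-yl]-2,2-dimethyl-7-(triisopropylsilyloxy)-2H-chromene, via sodium aryloxide 21 (not isolated)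
Conditions: NaH, THF, 0 °C; then 20, [Ir(cod)Cl]2 (2 mol %), (Sa,Sc,Sc)-O,O′-(1,1′-binaphthyl-2,2′-diyl)-N,N-bis(1-phenylethyl)phosphoramidite (4 mol %, catalyst preformed with n-PrNH2), THF, rt
Reagents that add atoms: none
Why: Iridium-catalysed asymmetric allylic etherification: the cyclometallated iridium–phosphoramidite complex ionises the carbonate to an allyl complex and the aryloxide attacks its substituted terminus anti to the metal, giving the branched ether with the C2 stereocentre set as S by the ligand, which fixes the allyl face bound to iridium.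

**Step 12**
Reactants: 22 the (S)-allyl aryl ether
Product: 24 (3S)-3-[2,2-dimethyl-7-(triisopropylsilyloxy)-2H-chromen-6-yl]-3-{2-[3-methyl-3-(triethylsilyloxy)butyl]-3,5-bis(triisopropylsilyloxy)phenoxy}propan-1-ol, via alkylborane 23 (not isolated)
Conditions: 9-BBN, THF, 0 °C to rt; then NaBO3·4H2O, H2O, rt
Reagents that add atoms: sodium perborate tetrahydrate, O.O.O.O.[Na+].[O-]OB=O
Why: Anti-Markovnikov hydroboration of the monosubstituted vinyl group by the bulky dialkylborane, much faster than attack on the hindered chromene alkene, followed by mild perborate oxidation of the C–B bond gives the primary alcohol without involving the stereocentre or the silyl ethers.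

**Step 13**
Reactants: 24 the (3S)-primary alcohol
Product: 26 (3S)-3-[2,2-dimethyl-7-(triisopropylsilyloxy)-2H-chromen-6-yl]-3-{2-[3-methyl-3-(triethylsilyloxy)butyl]-3,5-bis(triisopropylsilyloxy)phenoxy}propanoic acid, via aldehyde 25 (not isolated)
Conditions: TEMPO (cat.), PhI(OAc)2, MeCN–H2O, 0 °C to rt
Reagents that add atoms: water, O
Why: Nitroxyl-catalysed oxidation, with the oxoammonium salt regenerated by PhI(OAc)2, takes the primary alcohol to aldehyde 25 and through its hydrate to the acid under near-neutral conditions that avoid base-induced β-elimination of the aryloxide.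

**Step 14**
Reactants: 26 the (3S)-3-aryl-3-aryloxypropanoic acid
Product: 28 (2S)-2-[2,2-dimethyl-7-(triisopropylsilyloxy)-2H-chromen-6-yl]-8-[3-methyl-3-(triethylsilyloxy)butyl]-5,7-bis(triisopropylsilyloxy)chroman-4-one, via acid chloride 27 (not isolated)
Conditions: 1-chloro-N,N,2-trimethylprop-1-en-1-amine, CH2Cl2, 0 °C; then SnCl4, 2,6-di-tert-butyl-4-methylpyridine, CH2Cl2 (0.01 M), −78 °C
Reagents that add atoms: none
Why: The acid is converted under neutral conditions into acid chloride 27, whose SnCl4 complex is attacked by C4a of ring A, and loss of a proton from the arenium ion to the hindered pyridine restores the arene, as in the known intramolecular Friedel–Crafts acylation of 3-aryloxypropanoic acids to chroman-4-ones. Ring C closes as a six-membered ring by electrophilic aromatic substitution that forms C4–C4a, the acyl carbon becoming C4. No stereocentre is formed, and C2, set in step 11, is β to the acyl carbon and takes no part in the bond formation. The step needs regioselectivity, which the substrate secures: of the two carbons ortho to O1, C8 carries the side chain and only C4a is free, C6 cannot be reached by the three-atom tether, and C4a is ortho to O1 and the C5 silyloxy group and para to the C7 silyloxy group. Indanone formation on ring B is disfavoured because its only free ortho carbon is meta to both ring B oxygens. Low temperature, a mild Lewis acid and the absence of free HCl are meant to keep the electron-rich benzylic C2–O1 bond, the chromene alkene and the tertiary silyl ether from ionising.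

**Step 15**
Reactants: 28 the silyl-protected (2S)-flavanone
Product: 29 (2S)-5,7-dihydroxy-2-(7-hydroxy-2,2-dimethyl-2H-chromen-6-yl)-8-(3-hydroxy-3-methylbutyl)chroman-4-one
Conditions: HF·pyridine, pyridine, THF, 0 °C to rt
Reagents that add atoms: none
Why: Fluoride-mediated global desilylation cleaves the three aryl and the one tertiary alkyl silyl ether under buffered, weakly acidic conditions that avoid phenoxide-triggered opening of ring C, so the C2 configuration should be retained.

**Compound list**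

1 | phloroglucinol | Oc1cc(O)cc(O)c1 | starting material
2 | acrylic acid | C=CC(=O)O | starting material
3 | 3-(2,4,6-trihydroxyphenyl)propanoic acid | OC(=O)CCc1c(O)cc(O)cc1O | intermediate
4 | 5,7-dihydroxychroman-2-one | O=C1CCc2c(O)cc(O)cc2O1 | intermediate
5 | 5,7-bis(triisopropylsilyloxy)chroman-2-one | O=C1CCc2c(O[Si](C(C)C)(C(C)C)C(C)C)cc(O[Si](C(C)C)(C(C)C)C(C)C)cc2O1 | intermediate
6 | 4-[2-hydroxy-4,6-bis(triisopropylsilyloxy)phenyl]butan-2-one (present as its magnesium phenoxide) | CC(=O)CCc1c(O)cc(O[Si](C(C)C)(C(C)C)C(C)C)cc1O[Si](C(C)C)(C(C)C)C(C)C | intermediate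
7 | 2-(3-hydroxy-3-methylbutyl)-3,5-bis(triisopropylsilyloxy)phenol | CC(C)(O)CCc1c(O)cc(O[Si](C(C)C)(C(C)C)C(C)C)cc1O[Si](C(C)C)(C(C)C)C(C)C | intermediate
8 | triethylsilyl ether of 7 at both the phenol and the tertiary alcohol | CC[Si](CC)(CC)OC(C)(C)CCc1c(O[Si](CC)(CC)CC)cc(O[Si](C(C)C)(C(C)C)C(C)C)cc1O[Si](C(C)C)(C(C)C)C(C)C | intermediate
9 | 2-[3-methyl-3-(triethylsilyloxy)butyl]-3,5-bis(triisopropylsilyloxy)phenol | CC[Si](CC)(CC)OC(C)(C)CCc1c(O)cc(O[Si](C(C)C)(C(C)C)C(C)C)cc1O[Si](C(C)C)(C(C)C)C(C)C | intermediate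
10 | 4-bromoresorcinol | Oc1ccc(Br)c(O)c1 | starting material
11 | 3-methylbut-2-enoic acid | CC(C)=CC(=O)O | starting material
12 | 1-(5-bromo-2,4-dihydroxyphenyl)-3-methylbut-2-en-1-one | CC(C)=CC(=O)c1cc(Br)c(O)cc1O | intermediate
13 | 6-bromo-7-hydroxy-2,2-dimethylchroman-4-one | CC1(C)CC(=O)c2cc(Br)c(O)cc2O1 | intermediate
14 | 6-bromo-2,2-dimethyl-7-(triisopropylsilyloxy)chroman-4-one | CC1(C)CC(=O)c2cc(Br)c(O[Si](C(C)C)(C(C)C)C(C)C)cc2O1 | intermediate
15 | 6-bromo-2,2-dimethyl-7-(triisopropylsilyloxy)chroman-4-ol (racemic) | CC1(C)CC(O)c2cc(Br)c(O[Si](C(C)C)(C(C)C)C(C)C)cc2O1 | intermediate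
16 | 6-bromo-2,2-dimethyl-7-(triisopropylsilyloxy)-2H-chromene | CC1(C)C=Cc2cc(Br)c(O[Si](C(C)C)(C(C)C)C(C)C)cc2O1 | intermediate
17 | methyl acrylate | C=CC(=O)OC | starting material
18 | methyl (E)-3-[2,2-dimethyl-7-(triisopropylsilyloxy)-2H-chromen-6-yl]prop-2-enoate | COC(=O)/C=C/c1cc2c(cc1O[Si](C(C)C)(C(C)C)C(C)C)OC(C)(C)C=C2 | intermediate
19 | (E)-3-[2,2-dimethyl-7-(triisopropylsilyloxy)-2H-chromen-6-yl]prop-2-en-1-ol | OC/C=C/c1cc2c(cc1O[Si](C(C)C)(C(C)C)C(C)C)OC(C)(C)C=C2 | intermediate
20 | (E)-3-[2,2-dimethyl-7-(triisopropylsilyloxy)-2H-chromen-6-yl]prop-2-en-1-yl methyl carbonate | COC(=O)OC/C=C/c1cc2c(cc1O[Si](C(C)C)(C(C)C)C(C)C)OC(C)(C)C=C2 | intermediate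
21 | sodium 2-[3-methyl-3-(triethylsilyloxy)butyl]-3,5-bis(triisopropylsilyloxy)phenoxide | CC[Si](CC)(CC)OC(C)(C)CCc1c([O-])cc(O[Si](C(C)C)(C(C)C)C(C)C)cc1O[Si](C(C)C)(C(C)C)C(C)C.[Na+] | intermediate
22 | 6-[(1S)-1-{2-[3-methyl-3-(triethylsilyloxy)butyl]-3,5-bis(triisopropylsilyloxy)phenoxy}prop-2-en-1-yl]-2,2-dimethyl-7-(triisopropylsilyloxy)-2H-chromene | CC[Si](CC)(CC)OC(C)(C)CCc1c(O[Si](C(C)C)(C(C)C)C(C)C)cc(O[Si](C(C)C)(C(C)C)C(C)C)cc1O[C@H](c1cc2c(cc1O[Si](C(C)C)(C(C)C)C(C)C)OC(C)(C)C=C2)C=C | intermediate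
23 | 9-[(3S)-3-aryl-3-aryloxypropyl]-9-borabicyclo[3.3.1]nonane derived from 22 | CC[Si](CC)(CC)OC(C)(C)CCc1c(O[Si](C(C)C)(C(C)C)C(C)C)cc(O[Si](C(C)C)(C(C)C)C(C)C)cc1O[C@H](c1cc2c(cc1O[Si](C(C)C)(C(C)C)C(C)C)OC(C)(C)C=C2)CCB1C2CCCC1CCC2 | intermediate
24 | (3S)-3-[2,2-dimethyl-7-(triisopropylsilyloxy)-2H-chromen-6-yl]-3-{2-[3-methyl-3-(triethylsilyloxy)butyl]-3,5-bis(triisopropylsilyloxy)phenoxy}propan-1-ol | CC[Si](CC)(CC)OC(C)(C)CCc1c(O[Si](C(C)C)(C(C)C)C(C)C)cc(O[Si](C(C)C)(C(C)C)C(C)C)cc1O[C@H](c1cc2c(cc1O[Si](C(C)C)(C(C)C)C(C)C)OC(C)(C)C=C2)CCO | intermediate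
25 | (3S)-3-aryl-3-aryloxypropanal corresponding to 24 | CC[Si](CC)(CC)OC(C)(C)CCc1c(O[Si](C(C)C)(C(C)C)C(C)C)cc(O[Si](C(C)C)(C(C)C)C(C)C)cc1O[C@H](c1cc2c(cc1O[Si](C(C)C)(C(C)C)C(C)C)OC(C)(C)C=C2)CC=O | intermediate
26 | (3S)-3-[2,2-dimethyl-7-(triisopropylsilyloxy)-2H-chromen-6-yl]-3-{2-[3-methyl-3-(triethylsilyloxy)butyl]-3,5-bis(triisopropylsilyloxy)phenoxy}propanoic acid | CC[Si](CC)(CC)OC(C)(C)CCc1c(O[Si](C(C)C)(C(C)C)C(C)C)cc(O[Si](C(C)C)(C(C)C)C(C)C)cc1O[C@H](c1cc2c(cc1O[Si](C(C)C)(C(C)C)C(C)C)OC(C)(C)C=C2)CC(=O)O | intermediate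
27 | (3S)-acid chloride of 26 | CC[Si](CC)(CC)OC(C)(C)CCc1c(O[Si](C(C)C)(C(C)C)C(C)C)cc(O[Si](C(C)C)(C(C)C)C(C)C)cc1O[C@H](c1cc2c(cc1O[Si](C(C)C)(C(C)C)C(C)C)OC(C)(C)C=C2)CC(=O)Cl | intermediate
28 | (2S)-2-[2,2-dimethyl-7-(triisopropylsilyloxy)-2H-chromen-6-yl]-8-[3-methyl-3-(triethylsilyloxy)butyl]-5,7-bis(triisopropylsilyloxy)chroman-4-one | CC[Si](CC)(CC)OC(C)(C)CCc1c(O[Si](C(C)C)(C(C)C)C(C)C)cc(O[Si](C(C)C)(C(C)C)C(C)C)c2c1O[C@H](c1cc3c(cc1O[Si](C(C)C)(C(C)C)C(C)C)OC(C)(C)C=C3)CC2=O | intermediate
29 | (2S)-5,7-dihydroxy-2-(7-hydroxy-2,2-dimethyl-2H-chromen-6-yl)-8-(3-hydroxy-3-methylbutyl)chroman-4-one (CNP0423488.1) | CC(C)(O)CCc1c(O)cc(O)c2c1O[C@H](c1cc3c(cc1O)OC(C)(C)C=C3)CC2=O | target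

**Totals**

Total step count: 15.
Longest linear sequence: 11 steps (steps 5 to 15, from 4-bromoresorcinol).

**Steps most likely to fail**

Step 14. Lewis-acid ionisation of the doubly activated benzylic C2–O1 bond (loss of the aryloxide or racemisation), or cleavage of the tertiary silyl ether, may outpace acylation. The fallback sets out from acid 26 and comes back at flavanone 28. Coupling of 26 with dimethylamine hydrochloride (EDC·HCl, HOBt, i-Pr2NEt, CH2Cl2) should give the (3S)-N,N-dimethylpropanamide F6. Electrophilic amide activation with Tf2O and 2-fluoropyridine in CH2Cl2 at −78 to 0 °C lets C4a attack the activated amide in a Vilsmeier–Haack-type cyclisation without any metal Lewis acid, giving the cyclic (2S)-chroman-4-iminium triflate F7. Aqueous NaHCO3 then hydrolyses F7 to 28. The same C4–C4a bond is formed.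

Step 11. The electron-rich branched ether may re-ionise on the catalyst, eroding enantiomeric purity and isomerising to the linear ether; the ortho silyloxy group may slow ionisation; and the ambident aryloxide may undergo C-allylation. The fallback sets out from bromide 16 and phenol 9 and comes back at alcohol 24.
- Bromine–lithium exchange on 16 (n-BuLi, THF, −78 °C) and trapping with DMF should give 2,2-dimethyl-7-(triisopropylsilyloxy)-2H-chromene-6-carbaldehyde F1.
- Addition of the lithium enolate of methyl acetate (LiN(i-Pr)2, THF, −78 °C) should give racemic methyl 3-hydroxy-3-arylpropanoate F2.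
- Dess–Martin oxidation should give the β-keto ester F3.
- Asymmetric transfer hydrogenation with RuCl[(R,R)-TsDPEN](p-cymene) in HCO2H–Et3N should give the methyl (3R)-3-hydroxy-3-arylpropanoate F4; the sense follows from aryl alkyl ketones, where the (S,S) catalyst gives (S)-carbinols with the same priority order.
- Mitsunobu etherification of F4 with 9 (PPh3, DIAD, toluene, 0 °C) should proceed with inversion to the methyl (3S)-3-aryl-3-aryloxypropanoate F5.
- i-Bu2AlH in CH2Cl2 at −78 °C reduces F5 to 24.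

Step 15. The hindered aryl silyl ethers may be cleaved incompletely under conditions mild enough to avoid opening of ring C (racemisation at C2) or acid-induced cyclisation of the tertiary alcohol onto the C7 phenol. The fallback sets out from 28 and comes back at target 29, with a staged, orthogonal unmasking instead of one global step. KHF2 in MeOH–THF at rt, which is selective for aryl silyl ethers, should give the (2S)-flavanone triol still carrying the tertiary triethylsilyl ether F8. Brief treatment with pyridinium p-toluenesulfonate in MeOH at 0 °C then removes the alkyl silyl ether to give 29.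

**Further compounds**

F1 | step 11 | 2,2-dimethyl-7-(triisopropylsilyloxy)-2H-chromene-6-carbaldehyde | O=Cc1cc2c(cc1O[Si](C(C)C)(C(C)C)C(C)C)OC(C)(C)C=C2
F2 | step 11 | methyl 3-[2,2-dimethyl-7-(triisopropylsilyloxy)-2H-chromen-6-yl]-3-hydroxypropanoate (racemic) | COC(=O)CC(O)c1cc2c(cc1O[Si](C(C)C)(C(C)C)C(C)C)OC(C)(C)C=C2
F3 | step 11 | methyl 3-[2,2-dimethyl-7-(triisopropylsilyloxy)-2H-chromen-6-yl]-3-oxopropanoate | COC(=O)CC(=O)c1cc2c(cc1O[Si](C(C)C)(C(C)C)C(C)C)OC(C)(C)C=C2
F4 | step 11 | methyl (3R)-3-[2,2-dimethyl-7-(triisopropylsilyloxy)-2H-chromen-6-yl]-3-hydroxypropanoate | O[C@@H](c1cc2c(cc1O[Si](C(C)C)(C(C)C)C(C)C)OC(C)(C)C=C2)CC(=O)OC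
F5 | step 11 | methyl (3S)-3-[2,2-dimethyl-7-(triisopropylsilyloxy)-2H-chromen-6-yl]-3-{2-[3-methyl-3-(triethylsilyloxy)butyl]-3,5-bis(triisopropylsilyloxy)phenoxy}propanoate | CC[Si](CC)(CC)OC(C)(C)CCc1c(O[Si](C(C)C)(C(C)C)C(C)C)cc(O[Si](C(C)C)(C(C)C)C(C)C)cc1O[C@H](c1cc2c(cc1O[Si](C(C)C)(C(C)C)C(C)C)OC(C)(C)C=C2)CC(=O)OC
F6 | step 14 | (3S)-3-[2,2-dimethyl-7-(triisopropylsilyloxy)-2H-chromen-6-yl]-N,N-dimethyl-3-{2-[3-methyl-3-(triethylsilyloxy)butyl]-3,5-bis(triisopropylsilyloxy)phenoxy}propanamide | CC[Si](CC)(CC)OC(C)(C)CCc1c(O[Si](C(C)C)(C(C)C)C(C)C)cc(O[Si](C(C)C)(C(C)C)C(C)C)cc1O[C@H](c1cc2c(cc1O[Si](C(C)C)(C(C)C)C(C)C)OC(C)(C)C=C2)CC(=O)N(C)C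
F7 | step 14 | (2S)-N,N-dimethylchroman-4-iminium triflate corresponding to 28 | CC[Si](CC)(CC)OC(C)(C)CCc1c(O[Si](C(C)C)(C(C)C)C(C)C)cc(O[Si](C(C)C)(C(C)C)C(C)C)c2c1O[C@H](c1cc3c(cc1O[Si](C(C)C)(C(C)C)C(C)C)OC(C)(C)C=C3)CC2=[N+](C)C.[O-]S(=O)(=O)C(F)(F)F
F8 | step 15 | (2S)-5,7-dihydroxy-2-(7-hydroxy-2,2-dimethyl-2H-chromen-6-yl)-8-[3-methyl-3-(triethylsilyloxy)butyl]chroman-4-one | CC[Si](CC)(CC)OC(C)(C)CCc1c(O)cc(O)c2c1O[C@H](c1cc3c(cc1O)OC(C)(C)C=C3)CC2=O
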